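The cyclohexanone ring is traced back to a cyclopentane by a retro-α-ketol (acyloin) rearrangement. The key step exploits the α'-hydroxy α,β-epoxy ketone array of the carbocycle, C6(OH)–C1(=O)–C2(Me)–O–C3. A base-triggered 1,2-shift of the allylic ring carbon C5 from a tertiary carbinol carbon to an attached formyl carbon enlarges the five-membered ring to the six-membered one, unveils the C1 ketone and creates the C6 carbinol trans to the C5 side chain. The cis-oxirane, set beforehand by hydroxyl-directed epoxidation, is carried through. The precursor is a 2,3-epoxy-1-hydroxycyclopentane-1-carbaldehyde bearing the complete silyl-protected side chain; the two angelates and the side-chain epoxide follow.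

Key step: step 13

Numbering used below (target): ring C1 (C=O), C2 (methyl-bearing oxirane carbon), C3 (oxirane CH), C4 (CH2), C5 (CH with side chain), C6 (CH–O); side chain C7 (=CH2), C8 (CH–O), C9 (CH2), C10/C11 (oxirane).
Assumption: in step 7 the (2R,5R)-imidazolidinone is taken to give the (S)-aldehyde; should the sense of induction be the opposite one, the (2S,5S) catalyst is used.

Step 1
Reactants: 1 acrolein
Product: 3 2-bromoacrolein, via 2,3-dibromopropanal 2 (not isolated)
Conditions: Br2, CH2Cl2, −78 → 0 °C; then Et3N, 0 °C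
Reagents that add atoms: bromine, BrBr
Why: Bromine adds across the enal C=C and triethylamine then removes HBr from the 2,3-dibromide (bromination–dehydrobromination), which should give the α-bromo enal.

Step 2
Reactants: 3 2-bromoacrolein
Product: 5 (S)-2-bromohexa-1,5-dien-3-ol, via diisopinocampheylborinate ester 4 (not isolated)
Conditions: salt-free (−)-Ipc2B(allyl), Et2O, −78 °C; then NaOH, H2O2
Reagents that add atoms: (−)-B-allyldiisopinocampheylborane, C=CCB([C@@H]1C[C@@H]2C[C@H]([C@H]1C)C2(C)C)[C@@H]1C[C@@H]2C[C@H]([C@H]1C)C2(C)C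
Why: Brown asymmetric allylboration through a chair-like six-membered transition state, in which the isopinocampheyl groups of the (+)-α-pinene-derived reagent should direct allyl transfer to the Si face of the aldehyde and so set the (S)-carbinol centre (future C8).

Step 3
Reactants: 5 (S)-2-bromohexa-1,5-dien-3-ol
Product: 6 (S)-2-bromo-6-methylhepta-1,5-dien-3-ol
Conditions: 2-methylbut-2-ene (excess), RuCl2(=CHPh)(PCy3)(H2IMes) (second-generation Grubbs catalyst, 5 mol %), CH2Cl2, 40 °C
Reagents that add atoms: 2-methylbut-2-ene, CC=C(C)C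
Why: Olefin cross-metathesis of the terminal monosubstituted alkene with excess 2-methylbut-2-ene should install the prenyl terminus, the hindered 2-bromo-1-alkene being inert to the ruthenium carbene.

Step 4
Reactants: 6 (S)-2-bromo-6-methylhepta-1,5-dien-3-ol
Product: 7 (S)-[(2-bromo-6-methylhepta-1,5-dien-3-yl)oxy](tert-butyl)dimethylsilane
Conditions: TBSCl, imidazole, DMF, rt
Reagents that add atoms: tert-butyldimethylsilyl chloride, CC(C)(C)[Si](C)(C)Cl
Why: Standard silylation of the secondary alcohol, which masks the C8 oxygen against the organometallic, vanadium and oxidation steps that follow.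

Step 5
Reactants: 7 TBS ether of the bromodienol
Product: 10 [(S)-3-(tert-butyldimethylsilyloxy)-6-methylhepta-1,5-dien-2-yl]boronic acid, via alkenyllithium 8 (not isolated), via lithium triisopropoxyborate 9 (not isolated)
Conditions: t-BuLi (2.1 equiv), Et2O, −78 °C; B(OiPr)3, −78 °C → rt; aq. HCl
Reagents that add atoms: triisopropyl borate, CC(C)OB(OC(C)C)OC(C)C; water, O
Why: Bromine–lithium exchange followed by electrophilic borylation and hydrolysis of the borate should give the 1-substituted vinylboronic acid at −78 °C, where β-elimination of the allylic silyloxy group is slow.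

Step 6
Reactants: 11 hex-4-yn-1-ol
Product: 12 hex-4-ynal
Conditions: TEMPO (10 mol %), PhI(OAc)2, CH2Cl2, rt
Reagents that add atoms: none
Why: TEMPO-catalysed oxidation with PhI(OAc)2 should stop at the aldehyde and leave the internal alkyne untouched.

Step 7
Reactants: 10 alkenylboronic acid; 12 hex-4-ynal (excess)
Product: 13 (S)-2-[(S)-3-(tert-butyldimethylsilyloxy)-6-methylhepta-1,5-dien-2-yl]hex-4-ynal
Conditions: Cu(OAc)2 (0.3 equiv), (2R,5R)-5-benzyl-2-tert-butyl-3-methylimidazolidin-4-one·CF3CO2H (0.2 equiv), O2 (1 atm), 4 Å MS, EtOAc, rt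
Reagents that add atoms: none
Why: Enantioselective α-alkenylation of an aldehyde with an alkenylboronic acid by combined enamine and copper catalysis, in which the enamine of the chiral imidazolidinone formed at C2 of the six-carbon ynal should be alkenylated on its unshielded face, so the C5 stereocentre is set by catalyst control without migration of the new 1,1-disubstituted alkene.

Step 8
Reactants: 13 α-alkenyl hex-4-ynal
Product: 14 (S)-5-[(S)-3-(tert-butyldimethylsilyloxy)-6-methylhepta-1,5-dien-2-yl]-2-methylcyclopent-2-en-1-one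
Conditions: [Rh(dppe)]2(BF4)2 (10 mol %), acetone, rt
Reagents that add atoms: none
Why: Rhodium-catalysed intramolecular hydroacylation of a 4-alkynal (aldehyde C–H oxidative addition, net trans-hydrometalation of the alkyne, reductive elimination joining the acyl carbon to the methyl-bearing alkyne carbon) should give the 2-methylcyclopent-2-enone under neutral conditions that do not touch the epimerisable α'-centre.

Step 9
Reactants: 14 cyclopentenone
Product: 15 (1R,5S)-5-[(S)-3-(tert-butyldimethylsilyloxy)-6-methylhepta-1,5-dien-2-yl]-1-{[isopropoxy(dimethyl)silyl]methyl}-2-methylcyclopent-2-en-1-ol (hydroxyl cis to the side chain)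
Conditions: (iPrO)Me2SiCH2MgCl, LaCl3·2LiCl (0.3 equiv), THF, −78 → 0 °C; aq. NH4Cl
Reagents that add atoms: (isopropoxydimethylsilyl)methylmagnesium chloride, CC(C)O[Si](C)(C)C[Mg]Cl
Why: 1,2-Addition of the lanthanum-activated Grignard reagent (nucleophilic hydroxymethylation reagent of the Tamao type) should occur anti to the adjacent C5 side chain, which places the tertiary hydroxyl cis to that chain, while LaCl3 suppresses enolisation and conjugate addition.

Step 10
Reactants: 15 tertiary cyclopentenol
Product: 16 (1S,2R,3S,5S)-3-[(S)-3-(tert-butyldimethylsilyloxy)-6-methylhepta-1,5-dien-2-yl]-2-{[isopropoxy(dimethyl)silyl]methyl}-1-methyl-6-oxabicyclo[3.1.0]hexan-2-ol (oxirane, hydroxyl and side chain all cis)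
Conditions: VO(acac)2 (5 mol %), t-BuOOH (decane solution), CH2Cl2, 0 °C → rt
Reagents that add atoms: tert-butyl hydroperoxide, CC(C)(C)OO
Why: Hydroxyl-directed vanadium-catalysed epoxidation, in which the vanadate ester of the tertiary allylic alcohol should deliver oxygen to the syn face of the trisubstituted ring alkene only, so the oxirane is set cis to the hydroxyl and to the side chain while the non-allylic side-chain alkenes stay untouched.

Step 11
Reactants: 16 epoxy silane
Product: 17 (1S,2S,3S,5S)-3-[(S)-3-(tert-butyldimethylsilyloxy)-6-methylhepta-1,5-dien-2-yl]-2-(hydroxymethyl)-1-methyl-6-oxabicyclo[3.1.0]hexan-2-ol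
Conditions: 30% H2O2, KF, KHCO3, THF/MeOH, rt
Reagents that add atoms: hydrogen peroxide, OO
Why: Tamao oxidation (fluoride-assisted peroxide attack at silicon and 1,2-migration of carbon to oxygen) should unmask the primary alcohol under mild bicarbonate conditions that the epoxide and the TBS ether tolerate.

Step 12
Reactants: 17 epoxy diol
Product: 18 (1S,2R,3S,5S)-3-[(S)-3-(tert-butyldimethylsilyloxy)-6-methylhepta-1,5-dien-2-yl]-2-hydroxy-1-methyl-6-oxabicyclo[3.1.0]hexane-2-carbaldehyde
Conditions: SO3·pyridine, DMSO, iPr2NEt, CH2Cl2, 0 °C; product carried on crude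
Reagents that add atoms: none
Why: Parikh–Doering oxidation should convert the primary alcohol of the 1,2-diol into the aldehyde without C–C cleavage and leave the tertiary alcohol untouched.

Step 13
Reactants: 18 epoxy hydroxy aldehyde
Product: 19 (1S,3S,4S,6S)-4-[(S)-3-(tert-butyldimethylsilyloxy)-6-methylhepta-1,5-dien-2-yl]-3-hydroxy-1-methyl-7-oxabicyclo[4.1.0]heptan-2-one
Conditions: DBU (0.2 equiv), toluene, 0 °C → rt
Reagents that add atoms: none
Why: The amidine base reversibly forms the tertiary alkoxide, whose oxygen pushes the allylic ring carbon C5 in a suprafacial 1,2-shift from the carbinol carbon onto the formyl carbon, so that the five-membered ring becomes the six-membered one, the carbinol carbon becomes the C1 ketone and the formyl carbon the C6 carbinol (α-ketol or acyloin rearrangement). The closest known reaction type is the base-promoted ring-enlarging α-ketol rearrangement of 1-acylcycloalkanols (D-homoannulation type) and of tertiary α-hydroxy aldehydes. No ring is closed by cyclisation: the cyclohexanone arises by ring enlargement, C5 migrates with retention, and the oxirane and the C8 centre are untouched. The new C6 stereocentre is controlled kinetically by the anti arrangement of alkoxide and formyl oxygen in the non-chelated ion pair, which delivers the hydroxyl trans to the C5 side chain, and thermodynamically by the diequatorial preference of the two groups at this epimerisable position. The selectivity needed is migration of C5 rather than of the oxiranyl carbon C2, secured by the allylic, electron-richer nature of C5 against the electron-poor, strained oxiranyl carbon; Payne-type opening is excluded because alkoxide and oxirane are cis. The gain of a ketone from an aldehyde and the relief of cyclopentane strain should drive the step.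

Step 14
Reactants: 19 ring-enlarged ketol
Product: 20 (1S,3S,4S,6S)-3-hydroxy-4-[(S)-3-hydroxy-6-methylhepta-1,5-dien-2-yl]-1-methyl-7-oxabicyclo[4.1.0]heptan-2-one
Conditions: HF·pyridine, pyridine, THF, 0 °C → rt
Reagents that add atoms: none
Why: Buffered fluoride cleavage of the secondary TBS ether, a medium that the epoxy ketone and the α-ketol should survive.

Step 15
Reactants: 20 diol; 21 angelic acid (two equivalents enter the product, one for each hydroxyl)
Product: 23 (S)-6-methyl-2-[(1S,3S,4S,6S)-3-(angeloyloxy)-1-methyl-2-oxo-7-oxabicyclo[4.1.0]heptan-4-yl]hepta-1,5-dien-3-yl angelate, via angelic 2,4,6-trichlorobenzoic anhydride 22 (not isolated)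
Conditions: 21 (2.6 equiv), 2,4,6-Cl3C6H2COCl (2.6 equiv), Et3N (2.6 equiv), toluene, rt; then 20, toluene, 70 °C (no DMAP)
Reagents that add atoms: angelic acid (the second equivalent of 21), OC(=O)/C(C)=C\C
Why: Double acylation in which each of the two secondary hydroxyls (C6 and C8) takes one angeloyl group from one molecule of the mixed 2,4,6-trichlorobenzoic anhydride of angelic acid (Yamaguchi-type esterification without DMAP), conditions chosen because they should not isomerise the (Z)-2-methylbut-2-enoyl unit to the tigloyl isomer.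

Step 16
Reactants: 23 bis-angelate
Product: 24 target, (S)-1-[(R)-3,3-dimethyloxiran-2-yl]-3-[(1S,3S,4S,6S)-3-(angeloyloxy)-1-methyl-2-oxo-7-oxabicyclo[4.1.0]heptan-4-yl]but-3-en-2-yl angelate
Conditions: 1,2:4,5-di-O-isopropylidene-β-D-erythro-2,3-hexodiulo-2,6-pyranose (Shi ketone, 0.3 equiv), KHSO5 (as Oxone), K2CO3, Bu4NHSO4, MeCN/CH2(OMe)2/aq. Na2B4O7 buffer, 0 °C
Reagents that add atoms: potassium peroxymonosulfate, [K+].[O-]S(=O)(=O)OO
Why: Shi asymmetric epoxidation, in which the chiral dioxirane from the D-fructose-derived ketone should epoxidise only the electron-rich trisubstituted side-chain alkene through a spiro transition state and give the (R)-oxirane by reagent control, the 1,1-disubstituted alkene and the electron-poor angelate alkenes reacting far more slowly.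

Compound list
1 | acrolein (prop-2-enal) | C=CC=O | starting material
2 | 2,3-dibromopropanal | O=CC(Br)CBr | intermediate (not isolated)
3 | 2-bromoacrolein | C=C(Br)C=O | intermediate
4 | (S)-2-bromohexa-1,5-dien-3-yl diisopinocampheylborinate | C=C(Br)[C@H](CC=C)OB([C@@H]1C[C@@H]2C[C@H]([C@H]1C)C2(C)C)[C@@H]1C[C@@H]2C[C@H]([C@H]1C)C2(C)C | intermediate (not isolated)
5 | (S)-2-bromohexa-1,5-dien-3-ol | C=C(Br)[C@H](CC=C)O | intermediate
6 | (S)-2-bromo-6-methylhepta-1,5-dien-3-ol | C=C(Br)[C@H](CC=C(C)C)O | intermediate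
7 | (S)-[(2-bromo-6-methylhepta-1,5-dien-3-yl)oxy](tert-butyl)dimethylsilane | C=C(Br)[C@H](CC=C(C)C)O[Si](C)(C)C(C)(C)C | intermediate
8 | [(S)-3-(tert-butyldimethylsilyloxy)-6-methylhepta-1,5-dien-2-yl]lithium | [Li]C(=C)[C@H](CC=C(C)C)O[Si](C)(C)C(C)(C)C | intermediate (not isolated)
9 | lithium [(S)-3-(tert-butyldimethylsilyloxy)-6-methylhepta-1,5-dien-2-yl]triisopropoxyborate | [Li+].C=C([B-](OC(C)C)(OC(C)C)OC(C)C)[C@H](CC=C(C)C)O[Si](C)(C)C(C)(C)C | intermediate (not isolated)
10 | [(S)-3-(tert-butyldimethylsilyloxy)-6-methylhepta-1,5-dien-2-yl]boronic acid | C=C(B(O)O)[C@H](CC=C(C)C)O[Si](C)(C)C(C)(C)C | intermediate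
11 | hex-4-yn-1-ol | CC#CCCCO | starting material
12 | hex-4-ynal | CC#CCCC=O | intermediate
13 | (S)-2-[(S)-3-(tert-butyldimethylsilyloxy)-6-methylhepta-1,5-dien-2-yl]hex-4-ynal | C=C([C@H](CC=C(C)C)O[Si](C)(C)C(C)(C)C)[C@@H](C=O)CC#CC | intermediate
14 | (S)-5-[(S)-3-(tert-butyldimethylsilyloxy)-6-methylhepta-1,5-dien-2-yl]-2-methylcyclopent-2-en-1-one | C=C([C@H](CC=C(C)C)O[Si](C)(C)C(C)(C)C)[C@@H]1CC=C(C)C1=O | intermediate
15 | (1R,5S)-5-[(S)-3-(tert-butyldimethylsilyloxy)-6-methylhepta-1,5-dien-2-yl]-1-{[isopropoxy(dimethyl)silyl]methyl}-2-methylcyclopent-2-en-1-ol | C=C([C@H](CC=C(C)C)O[Si](C)(C)C(C)(C)C)[C@@H]1CC=C(C)[C@@]1(O)C[Si](C)(C)OC(C)C | intermediate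
16 | (1S,2R,3S,5S)-3-[(S)-3-(tert-butyldimethylsilyloxy)-6-methylhepta-1,5-dien-2-yl]-2-{[isopropoxy(dimethyl)silyl]methyl}-1-methyl-6-oxabicyclo[3.1.0]hexan-2-ol | C=C([C@H](CC=C(C)C)O[Si](C)(C)C(C)(C)C)[C@@H]1C[C@@H]2O[C@]2(C)[C@@]1(O)C[Si](C)(C)OC(C)C | intermediate
17 | (1S,2S,3S,5S)-3-[(S)-3-(tert-butyldimethylsilyloxy)-6-methylhepta-1,5-dien-2-yl]-2-(hydroxymethyl)-1-methyl-6-oxabicyclo[3.1.0]hexan-2-ol | C=C([C@H](CC=C(C)C)O[Si](C)(C)C(C)(C)C)[C@@H]1C[C@@H]2O[C@]2(C)[C@@]1(O)CO | intermediate
18 | (1S,2R,3S,5S)-3-[(S)-3-(tert-butyldimethylsilyloxy)-6-methylhepta-1,5-dien-2-yl]-2-hydroxy-1-methyl-6-oxabicyclo[3.1.0]hexane-2-carbaldehyde | C=C([C@H](CC=C(C)C)O[Si](C)(C)C(C)(C)C)[C@@H]1C[C@@H]2O[C@]2(C)[C@@]1(O)C=O | intermediate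
19 | (1S,3S,4S,6S)-4-[(S)-3-(tert-butyldimethylsilyloxy)-6-methylhepta-1,5-dien-2-yl]-3-hydroxy-1-methyl-7-oxabicyclo[4.1.0]heptan-2-one | C=C([C@H](CC=C(C)C)O[Si](C)(C)C(C)(C)C)[C@@H]1C[C@@H]2O[C@]2(C)C(=O)[C@H]1O | intermediate
20 | (1S,3S,4S,6S)-3-hydroxy-4-[(S)-3-hydroxy-6-methylhepta-1,5-dien-2-yl]-1-methyl-7-oxabicyclo[4.1.0]heptan-2-one | C=C([C@H](CC=C(C)C)O)[C@@H]1C[C@@H]2O[C@]2(C)C(=O)[C@H]1O | intermediate
21 | angelic acid, (Z)-2-methylbut-2-enoic acid | OC(=O)/C(C)=C\C | starting material
22 | angelic 2,4,6-trichlorobenzoic anhydride | O=C(OC(=O)/C(C)=C\C)c1c(Cl)cc(Cl)cc1Cl | intermediate (not isolated)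
23 | (S)-6-methyl-2-[(1S,3S,4S,6S)-3-(angeloyloxy)-1-methyl-2-oxo-7-oxabicyclo[4.1.0]heptan-4-yl]hepta-1,5-dien-3-yl angelate | C=C([C@H](CC=C(C)C)OC(=O)/C(C)=C\C)[C@@H]1C[C@@H]2O[C@]2(C)C(=O)[C@H]1OC(=O)/C(C)=C\C | intermediate
24 | (S)-1-[(R)-3,3-dimethyloxiran-2-yl]-3-[(1S,3S,4S,6S)-3-(angeloyloxy)-1-methyl-2-oxo-7-oxabicyclo[4.1.0]heptan-4-yl]but-3-en-2-yl angelate | C=C([C@H](C[C@H]1OC1(C)C)OC(=O)/C(C)=C\C)[C@@H]1C[C@@H]2O[C@]2(C)C(=O)[C@H]1OC(=O)/C(C)=C\C | target

Total step count: 16. Longest linear sequence: 15 steps (steps 1–5 and 7–16, from acrolein).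

Steps most likely to fail

Step 13 (key step). What may go wrong: competing migration of the oxiranyl carbon, base-induced enediol equilibration of the product ketol, or degradation of the epoxy hydroxy aldehyde before it rearranges. The fallback reverses the order of ring enlargement and epoxidation. It sets out from 15: Tamao oxidation (H2O2, KF, KHCO3) would give the cyclopentene diol F1, Parikh–Doering oxidation the hydroxy aldehyde F2, and DBU the ring-enlarged α'-hydroxy enone F3, the conjugated thermodynamic sink of the ketol manifold whichever ring carbon migrates. HF·pyridine would then give the diol F4 and angeloylation as in step 15 the bis-angelate enone F5. Luche reduction (NaBH4, CeCl3·7H2O, MeOH, −78 °C) would give the pseudo-equatorial allylic alcohol F6, cis to the C5 side chain, and VO(acac)2/t-BuOOH the syn epoxy alcohol F7. Dess–Martin oxidation of F7 comes back to the route at 23.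

Step 7. What may go wrong: sluggish coupling of the hindered α-branched alkenylboronic acid, poor enantiofacial control, or racemisation of the α-alkenyl aldehyde. The fallback is an auxiliary-controlled alkylation. It sets out from 7: bromine–lithium exchange and opening of ethylene oxide (BF3·OEt2) would give the homoallylic alcohol F8, Dess–Martin oxidation the β,γ-unsaturated aldehyde F9, and condensation with RAMP the hydrazone F10. Deprotonation with LDA and alkylation with 1-bromobut-2-yne would give the alkylated hydrazone F11, and cleavage with aqueous oxalic acid comes back to the route at 13.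

Step 15. What may go wrong: Z to E isomerisation of the activated angeloyl unit (tiglate formation) and incomplete acylation of the hindered C6 hydroxyl next to the ketone. The fallback forms each ester carbonyl at the alcohol by carbonylation instead of activating angelic acid, and it generates no carbanion next to the ester that could attack the C1 ketone. It sets out from 20: palladium-catalysed alkoxycarbonylation of (Z)-2-bromobut-2-ene (excess; Pd(OAc)2, Xantphos, CO 1 atm, iPr2NEt, toluene, 70 °C) should let each hydroxyl trap an acyl-palladium intermediate that is formed with retention of the alkene geometry of the bromide, and it comes back to the route at 23. No compound outside the compound list is made on this path (entry F0).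

Further compounds
F1 | step 13 | (1R,5S)-5-[(S)-3-(tert-butyldimethylsilyloxy)-6-methylhepta-1,5-dien-2-yl]-1-(hydroxymethyl)-2-methylcyclopent-2-en-1-ol | C=C([C@H](CC=C(C)C)O[Si](C)(C)C(C)(C)C)[C@@H]1CC=C(C)[C@@]1(O)CO
F2 | step 13 | 5-[(S)-3-(tert-butyldimethylsilyloxy)-6-methylhepta-1,5-dien-2-yl]-1-hydroxy-2-methylcyclopent-2-ene-1-carbaldehyde (hydroxyl cis to the side chain) | C=C([C@H](CC=C(C)C)O[Si](C)(C)C(C)(C)C)[C@@H]1CC=C(C)[C@@]1(O)C=O
F3 | step 13 | (5S,6S)-5-[(S)-3-(tert-butyldimethylsilyloxy)-6-methylhepta-1,5-dien-2-yl]-6-hydroxy-2-methylcyclohex-2-en-1-one | C=C([C@H](CC=C(C)C)O[Si](C)(C)C(C)(C)C)[C@@H]1CC=C(C)C(=O)[C@H]1O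
F4 | step 13 | (5S,6S)-6-hydroxy-5-[(S)-3-hydroxy-6-methylhepta-1,5-dien-2-yl]-2-methylcyclohex-2-en-1-one | C=C([C@H](CC=C(C)C)O)[C@@H]1CC=C(C)C(=O)[C@H]1O
F5 | step 13 | bis-angelate of F4 | C=C([C@H](CC=C(C)C)OC(=O)/C(C)=C\C)[C@@H]1CC=C(C)C(=O)[C@H]1OC(=O)/C(C)=C\C
F6 | step 13 | allylic alcohol from reduction of F5 (C1 hydroxyl cis to the C5 side chain, trans to the C6 angelate) | C=C([C@H](CC=C(C)C)OC(=O)/C(C)=C\C)[C@@H]1CC=C(C)[C@H](O)[C@H]1OC(=O)/C(C)=C\C
F7 | step 13 | 2,3-epoxy alcohol from F6 (oxirane cis to the C1 hydroxyl and the C5 side chain) | C=C([C@H](CC=C(C)C)OC(=O)/C(C)=C\C)[C@@H]1C[C@@H]2O[C@]2(C)[C@H](O)[C@H]1OC(=O)/C(C)=C\C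
F8 | step 7 | (S)-4-(tert-butyldimethylsilyloxy)-7-methyl-3-methyleneoct-6-en-1-ol | C=C(CCO)[C@H](CC=C(C)C)O[Si](C)(C)C(C)(C)C
F9 | step 7 | (S)-4-(tert-butyldimethylsilyloxy)-7-methyl-3-methyleneoct-6-enal | C=C(CC=O)[C@H](CC=C(C)C)O[Si](C)(C)C(C)(C)C
F10 | step 7 | RAMP hydrazone of F9 | C=C([C@H](CC=C(C)C)O[Si](C)(C)C(C)(C)C)C/C=N/N1CCC[C@@H]1COC
F11 | step 7 | RAMP hydrazone of 13 | C=C([C@H](CC=C(C)C)O[Si](C)(C)C(C)(C)C)[C@@H](/C=N/N1CCC[C@@H]1COC)CC#CC
F0 | step 15 | none | none
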